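**Strategy.** The oxan-4-one ring is divided into two three-atom halves, O1–C2–C3 and C4–C5–C6. The key step exploits the β-alkoxy ketone relationship of ring oxygen O1 to the C4 carbonyl through C5–C6, next to the acyl-type C3–C4 bond: a β-oxido alkyllithium carrying the preset C2 carbinol acylates an (E)-γ-hydroxy enoyl Weinreb amide carrying the preset side-chain carbinol, and the enone released in the same flask is closed by 6-endo oxa-Michael addition of O1 to C6, which places the C6 substituent cis to the C2 aryl group. The precursors are an acyclic iodohydrin and an acyclic enamide; hydrogenolysis of two benzyl ethers then gives the target.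

Key step: step 6

Remark: compounds 1, 4, 5 and 10 are taken as catalogue chemicals; the target is read as the 2,6-cis oxan-4-one (2S,6R) with an (S)-carbinol in the side chain.

**Step 1**
Reactants: 1 1-[4-(benzyloxy)-3-methoxyphenyl]-2-bromoethan-1-one
Product: 2 (1R)-1-[4-(benzyloxy)-3-methoxyphenyl]-2-bromoethan-1-ol
Conditions: (R)-2-methyl-CBS-oxazaborolidine (10 mol%), BH3·SMe2, THF, 0 °C; MeOH quench
Reagents that add atoms: none
Why: Corey–Bakshi–Shibata reduction, in which the oxazaborolidine–borane complex binds the ketone with the aryl group as the large substituent and delivers hydride to one face, the (R)-catalyst giving the (R)-bromohydrin (CH2Br outranks aryl in the descriptor) while the C–Br bond and the benzyl ether are left alone.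

**Step 2**
Reactants: 2 (1R)-1-[4-(benzyloxy)-3-methoxyphenyl]-2-bromoethan-1-ol
Product: 3 (1R)-1-[4-(benzyloxy)-3-methoxyphenyl]-2-iodoethan-1-ol
Conditions: NaI, acetone, 50 °C, dark
Reagents that add atoms: sodium iodide, [Na+].[I-]
Why: Finkelstein halide exchange (SN2 at the primary carbon, driven by precipitation of NaBr) installs the iodide needed for clean low-temperature iodine–lithium exchange without touching the carbinol stereocenter.

**Step 3**
Reactants: 4 1-(benzyloxy)-4-bromobenzene; 5 (S)-epichlorohydrin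
Product: 7 (2S)-1-[4-(benzyloxy)phenyl]-3-chloropropan-2-ol, via aryl Grignard reagent 6 (not isolated)
Conditions: Mg, THF, 50 °C; then CuI (10 mol%), 5, −40 to 0 °C; 1 M HCl
Reagents that add atoms: none
Why: Copper-catalysed Grignard opening of the epoxide at its unsubstituted carbon (SN2) is faster than displacement of chloride, so the stereocenter of 5 should be carried unchanged into the (S)-chlorohydrin.

**Step 4**
Reactants: 7 (2S)-1-[4-(benzyloxy)phenyl]-3-chloropropan-2-ol
Product: 9 (2S)-1-[4-(benzyloxy)phenyl]but-3-en-2-ol, via benzyl oxirane 8 (not isolated)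
Conditions: Me3S+ I− (4 equiv), n-BuLi (3.8 equiv), THF, −10 °C to rt
Reagents that add atoms: trimethylsulfonium iodide, C[S+](C)C.[I-]
Why: One equivalent of ylide acts as base and closes the chlorohydrin to oxirane 8, a second opens it at the terminal carbon, and the resulting sulfonium betaine eliminates dimethyl sulfide to the allylic alkoxide (one-carbon epoxide-to-allylic-alcohol homologation with dimethylsulfonium methylide), none of which touches the carbinol center.

**Step 5**
Reactants: 9 (2S)-1-[4-(benzyloxy)phenyl]but-3-en-2-ol; 10 N-methoxy-N-methylprop-2-enamide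
Product: 11 (2E,4S)-5-[4-(benzyloxy)phenyl]-4-hydroxy-N-methoxy-N-methylpent-2-enamide
Conditions: 10 (3 equiv), second-generation Hoveyda–Grubbs catalyst RuCl2(H2IMes)(=CH-C6H4-2-OiPr) (5 mol%), CH2Cl2, 40 °C
Reagents that add atoms: none
Why: Olefin cross-metathesis between a terminal allylic alcohol and an electron-poor acrylamide that does not homodimerise should be selective for the cross product and give the E-alkene under thermodynamic control, the carbinol center not being involved.

**Step 6**
Reactants: 3 (1R)-1-[4-(benzyloxy)-3-methoxyphenyl]-2-iodoethan-1-ol; 11 (2E,4S)-5-[4-(benzyloxy)phenyl]-4-hydroxy-N-methoxy-N-methylpent-2-enamide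
Product: 16 (2S,6R)-2-[4-(benzyloxy)-3-methoxyphenyl]-6-[(1S)-2-[4-(benzyloxy)phenyl]-1-hydroxyethyl]oxan-4-one, via beta-oxido alkyllithium 12 (not isolated), via chloromagnesium alkoxide 13 (not isolated), via tetrahedral N-methoxy-N-methyl adduct 14 (not isolated), via open-chain hydroxy enone 15 (not isolated)
Conditions: 3 (1.3 equiv): MeLi (1.0 equiv) then t-BuLi (2.1 equiv), Et2O, −78 °C; 11: i-PrMgCl (1.0 equiv), THF, −40 °C; combine at −78 °C; AcOH, −78 to 0 °C; then DBU, rt, same flask
Reagents that add atoms: none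
Why: O-Deprotonation and iodine–lithium exchange turn 3 into the β-oxido alkyllithium 12, whose primary carbanion (C3) adds to the Weinreb carbonyl (C4) of the pre-metalated amide 13 to give the chelated tetrahedral adduct 14; acetic acid collapses 14 to enone 15, and DBU then promotes reversible intramolecular oxa-Michael addition of the benzylic hydroxyl (O1) to the enone β-carbon (C6). The closest known reaction types are halogen–lithium exchange followed by Weinreb ketone synthesis, and base-mediated oxa-Michael cyclisation of β-hydroxy enones to cis-2,6-disubstituted oxan-4-ones. The ring closes in the 6-endo-trig mode. C2 and the side-chain carbinol come unchanged from 3 and 11, and the new C6 center is set by C2 under thermodynamic control, since Michael/retro-Michael equilibration should funnel the material into the chair with the C2 aryl group and the C6 side chain both equatorial (2,6-cis, 6R). The step needs carbonyl addition over conjugate addition, which the hard alkyllithium, the Weinreb chelate and the anionic γ-alkoxide of 13 should secure, and survival of 12 against β-elimination, which −78 °C and the poor leaving-group ability of oxide should secure. O1 is the only competent nucleophile for C6 because the E-alkene holds the side-chain hydroxyl away from C4 and its addition to C6 would give a strained oxirane.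

**Step 7**
Reactants: 16 (2S,6R)-2-[4-(benzyloxy)-3-methoxyphenyl]-6-[(1S)-2-[4-(benzyloxy)phenyl]-1-hydroxyethyl]oxan-4-one
Product: 17 (2S,6R)-2-(4-hydroxy-3-methoxyphenyl)-6-[(1S)-1-hydroxy-2-(4-hydroxyphenyl)ethyl]oxan-4-one
Conditions: H2 (1 atm), 10% Pd/C, EtOAc/MeOH, rt
Reagents that add atoms: none
Why: Catalytic hydrogenolysis should cleave the two aryl benzyl ethers rapidly, while the hindered benzylic C2–O1 bond of the ring and the saturated ketone are expected to survive at 1 atm and short reaction time.

**Compound list**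

1 | 1-[4-(benzyloxy)-3-methoxyphenyl]-2-bromoethan-1-one | COc1cc(C(=O)CBr)ccc1OCc1ccccc1 | starting material
2 | (1R)-1-[4-(benzyloxy)-3-methoxyphenyl]-2-bromoethan-1-ol | COc1cc([C@@H](O)CBr)ccc1OCc1ccccc1 | intermediate
3 | (1R)-1-[4-(benzyloxy)-3-methoxyphenyl]-2-iodoethan-1-ol | COc1cc([C@@H](O)CI)ccc1OCc1ccccc1 | intermediate
4 | 1-(benzyloxy)-4-bromobenzene | Brc1ccc(OCc2ccccc2)cc1 | starting material
5 | (S)-epichlorohydrin, (2S)-2-(chloromethyl)oxirane | ClC[C@@H]1CO1 | starting material
6 | [4-(benzyloxy)phenyl]magnesium bromide | Br[Mg]c1ccc(OCc2ccccc2)cc1 | intermediate (not isolated)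
7 | (2S)-1-[4-(benzyloxy)phenyl]-3-chloropropan-2-ol | ClC[C@@H](O)Cc1ccc(OCc2ccccc2)cc1 | intermediate
8 | (2S)-2-[4-(benzyloxy)benzyl]oxirane | C1O[C@H]1Cc1ccc(OCc2ccccc2)cc1 | intermediate (not isolated)
9 | (2S)-1-[4-(benzyloxy)phenyl]but-3-en-2-ol | C=C[C@@H](O)Cc1ccc(OCc2ccccc2)cc1 | intermediate
10 | N-methoxy-N-methylprop-2-enamide | C=CC(=O)N(C)OC | starting material
11 | (2E,4S)-5-[4-(benzyloxy)phenyl]-4-hydroxy-N-methoxy-N-methylpent-2-enamide | CON(C)C(=O)/C=C/[C@@H](O)Cc1ccc(OCc2ccccc2)cc1 | intermediate
12 | lithium (1S)-1-[4-(benzyloxy)-3-methoxyphenyl]-2-lithioethan-1-olate (same spatial arrangement as 3; descriptor changes by priority only) | COc1cc([C@@H](O[Li])C[Li])ccc1OCc1ccccc1 | intermediate (not isolated)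
13 | chloromagnesium (2E,4S)-5-[4-(benzyloxy)phenyl]-1-[methoxy(methyl)amino]-1-oxopent-2-en-4-olate | CON(C)C(=O)/C=C/[C@@H](O[Mg]Cl)Cc1ccc(OCc2ccccc2)cc1 | intermediate (not isolated)
14 | tetrahedral adduct of 12 and 13: dilithium/chloromagnesium salt of (1S,4E,6S)-1-[4-(benzyloxy)-3-methoxyphenyl]-7-[4-(benzyloxy)phenyl]-3-[methoxy(methyl)amino]hept-4-ene-1,3,6-triol | COc1cc([C@@H](O[Li])CC(O[Li])(N(C)OC)/C=C/[C@@H](O[Mg]Cl)Cc2ccc(OCc3ccccc3)cc2)ccc1OCc1ccccc1 | intermediate (not isolated)
15 | (1S,4E,6S)-1-[4-(benzyloxy)-3-methoxyphenyl]-7-[4-(benzyloxy)phenyl]-1,6-dihydroxyhept-4-en-3-one | COc1cc([C@@H](O)CC(=O)/C=C/[C@@H](O)Cc2ccc(OCc3ccccc3)cc2)ccc1OCc1ccccc1 | intermediate (not isolated)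
16 | (2S,6R)-2-[4-(benzyloxy)-3-methoxyphenyl]-6-[(1S)-2-[4-(benzyloxy)phenyl]-1-hydroxyethyl]oxan-4-one | COc1cc([C@@H]2CC(=O)C[C@H]([C@@H](O)Cc3ccc(OCc4ccccc4)cc3)O2)ccc1OCc1ccccc1 | intermediate
17 | (2S,6R)-2-(4-hydroxy-3-methoxyphenyl)-6-[(1S)-1-hydroxy-2-(4-hydroxyphenyl)ethyl]oxan-4-one | COc1cc([C@@H]2CC(=O)C[C@H]([C@@H](O)Cc3ccc(O)cc3)O2)ccc1O | target

**Step count.** Total: 7 steps. Longest linear sequence: 5 steps (steps 3, 4, 5, 6, 7).

**Steps most likely to fail**

1. Step 6. The β-oxido alkyllithium may eliminate lithium oxide to the styrene before it is acylated, conjugate addition may compete with carbonyl addition, and the benzylic β-hydroxy ketone may dehydrate or undergo retro-aldol cleavage during the base-mediated ring closure. The fallback makes the C2–C3 bond by an aldol reaction instead of the C3–C4 bond by acylation; it sets out from 11 and comes back at 15. Compound 11 would be silylated (TBSCl, imidazole, DMF) to (2E,4S)-5-[4-(benzyloxy)phenyl]-4-[(tert-butyldimethylsilyl)oxy]-N-methoxy-N-methylpent-2-enamide F1. MeMgBr (THF, 0 °C) should convert F1 into the methyl enone (3E,5S)-6-[4-(benzyloxy)phenyl]-5-[(tert-butyldimethylsilyl)oxy]hex-3-en-2-one F2. Enolisation of F2 with (+)-Ipc2BCl and Et3N (Et2O, 0 °C) and addition to commercial 4-(benzyloxy)-3-methoxybenzaldehyde at −78 °C, with H2O2 work-up, is a diisopinocampheylboron-mediated methyl-ketone aldol reaction. This reagent enantiomer is expected to direct the enolate to the Si face of the aldehyde, which corresponds to the (S)-carbinol, and should give (1S,4E,6S)-1-[4-(benzyloxy)-3-methoxyphenyl]-7-[4-(benzyloxy)phenyl]-6-[(tert-butyldimethylsilyl)oxy]-1-hydroxyhept-4-en-3-one F3. HF·pyridine (THF) would remove the silyl group to give 15, which DBU should close to 16 as in step 6.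

2. Step 7. Over-reduction is the concern: hydrogenolysis of the ring benzylic C2–O1 bond of the electron-rich aryl ether may compete with cleavage of the benzyl ethers. The fallback abandons reduction in favour of Lewis-acid dealkylation; it sets out from 16 and comes back at 17. BCl3 with pentamethylbenzene as benzyl-cation scavenger (CH2Cl2, −78 °C) should cleave both aryl benzyl ethers without hydrogen; no new compound is made on the way.

3. Step 5. The metathesis may stall after catalyst decomposition, and the allylic alcohol may homodimerise or isomerise to the ketone through ruthenium hydrides. The fallback builds the enamide by olefination of an aldehyde; it sets out from 9 and comes back at 11. Compound 9 would be silylated (TESCl, imidazole) to (2S)-{[1-(4-(benzyloxy)phenyl)but-3-en-2-yl]oxy}triethylsilane F4. Oxidative cleavage of the vinyl group (OsO4 cat., NaIO4, 2,6-lutidine, dioxane/water) should give (2S)-3-[4-(benzyloxy)phenyl]-2-[(triethylsilyl)oxy]propanal F5. Horner–Wadsworth–Emmons olefination with diethyl {2-[methoxy(methyl)amino]-2-oxoethyl}phosphonate (LiCl, DIPEA, MeCN) should give (2E,4S)-5-[4-(benzyloxy)phenyl]-N-methoxy-N-methyl-4-[(triethylsilyl)oxy]pent-2-enamide F6. HF·pyridine would then release 11.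

**Further compounds**

F1 | step 6 | (2E,4S)-5-[4-(benzyloxy)phenyl]-4-[(tert-butyldimethylsilyl)oxy]-N-methoxy-N-methylpent-2-enamide | CON(C)C(=O)/C=C/[C@@H](O[Si](C)(C)C(C)(C)C)Cc1ccc(OCc2ccccc2)cc1
F2 | step 6 | (3E,5S)-6-[4-(benzyloxy)phenyl]-5-[(tert-butyldimethylsilyl)oxy]hex-3-en-2-one | CC(=O)/C=C/[C@@H](O[Si](C)(C)C(C)(C)C)Cc1ccc(OCc2ccccc2)cc1
F3 | step 6 | (1S,4E,6S)-1-[4-(benzyloxy)-3-methoxyphenyl]-7-[4-(benzyloxy)phenyl]-6-[(tert-butyldimethylsilyl)oxy]-1-hydroxyhept-4-en-3-one | COc1cc([C@@H](O)CC(=O)/C=C/[C@@H](O[Si](C)(C)C(C)(C)C)Cc2ccc(OCc3ccccc3)cc2)ccc1OCc1ccccc1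
F0 | step 7 | none | none
F4 | step 5 | (2S)-{[1-(4-(benzyloxy)phenyl)but-3-en-2-yl]oxy}triethylsilane | C=C[C@@H](O[Si](CC)(CC)CC)Cc1ccc(OCc2ccccc2)cc1
F5 | step 5 | (2S)-3-[4-(benzyloxy)phenyl]-2-[(triethylsilyl)oxy]propanal | O=C[C@@H](O[Si](CC)(CC)CC)Cc1ccc(OCc2ccccc2)cc1
F6 | step 5 | (2E,4S)-5-[4-(benzyloxy)phenyl]-N-methoxy-N-methyl-4-[(triethylsilyl)oxy]pent-2-enamide | CON(C)C(=O)/C=C/[C@@H](O[Si](CC)(CC)CC)Cc1ccc(OCc2ccccc2)cc1
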